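## Retrosynthetic overview
1. Herboxidiene comes from the methyl ester 28 by LiOH hydrolysis, and 28 from TBS ether 27 by desilylation. Ester 28 is not taken from the acid forward.
2. The (E,E)-diene is made last, by Suzuki coupling at C9–C10 between THP vinyl iodide **10** and the E-alkenylborane from epoxy-alkyne **26**.
3. The THP ring (C3 stereocentre) is formed first, on the left side, by thermodynamic oxa-Michael cyclisation of an anti-crotylation product. The vinyl iodide comes from Negishi carboalumination of the terminal alkyne.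
4. On the right side the epoxide is formed before the diene exists, by Shi epoxidation of an E-trisubstituted alkene. That alkene comes from cross-metathesis (CM) of a Z-crotylation-derived vinyl stereotriad (from (R)-lactate) with a Roche-derived 1,1-disubstituted alkene.
5. C11≡C10 is then built from the primary alcohol by oxidation and Ohira–Bestmann homologation.

Assumptions (one line): the Ipc₂B antipodes (Si-face on 1, Re-face on 14) and the D-fructose Shi ketone give the required faces; 4 is available as the E isomer.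

## Route

**Step 1**
Reactants: 1 (3-(trimethylsilyl)prop-2-ynal), 2 (trans-2-butene)
Product: 3, (3S,4S)-4-methyl-1-(trimethylsilyl)hex-5-en-1-yn-3-ol (anti)
Conditions: (E)-crotyl-B(Ipc)₂ [2, t-BuOK/n-BuLi; Ipc₂B-OMe from (+)-α-pinene; BF₃·OEt₂], THF, –78 °C; then NaBO₃·4H₂O
Reagents that add atoms: trans-2-butene (2), C/C=C/C (crotyl unit)
Why: Brown crotylboration; the E-crotyl reagent via a chair transition state gives the anti product, and the Ipc antipode sets the Si-face attack, fixing C6 and C7 in one step.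

**Step 2**
Reactants: 3, 4 (methyl (E)-3-bromoacrylate)
Product: 5, methyl (2E,6S,7S)-7-hydroxy-6-methyl-9-(trimethylsilyl)non-2-en-8-ynoate
Conditions: 9-BBN (2.2 equiv), THF, 0 °C→rt; then 4, Pd(dppf)Cl₂, K₃PO₄ (aq), THF/DMF, 50 °C
Reagents that add atoms: 4, COC(=O)/C=C/Br (adds the CH=CH–CO₂Me unit)
Why: 9-BBN hydroborates only the terminal vinyl group, and B-alkyl Suzuki coupling with the E-bromoenoate installs the oxa-Michael acceptor with retention of alkene geometry. No new stereocentre is made and the existing ones are untouched.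

**Step 3**
Reactants: 5
Product: 6, methyl 2-[(2R,5S,6S)-5-methyl-6-(TMS-ethynyl)oxan-2-yl]acetate
Conditions: t-BuOK (0.3 equiv), THF, –78→0 °C
Reagents that add atoms: none
Why: Intramolecular oxa-Michael addition is reversible, so it funnels to the all-equatorial 2,6-cis THP. C3 is set cis to C7, and C6 and C7 are already fixed.

**Step 4**
Reactants: 6
Product: 7, methyl 2-[(2R,5S,6S)-6-ethynyl-5-methyloxan-2-yl]acetate
Conditions: K₂CO₃, MeOH, rt
Reagents that add atoms: none
Why: Protodesilylation of the alkynyl TMS group; the methyl ester is untouched.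

**Step 5**
Reactants: 7, 8 (trimethylaluminium), 9 (iodine)
Product: 10, methyl 2-[(2R,5S,6S)-6-[(1E)-1-iodoprop-1-en-2-yl]-5-methyloxan-2-yl]acetate
Conditions: Me₃Al, Cp₂ZrCl₂, CH₂Cl₂, rt; then I₂, THF, –30 °C
Reagents that add atoms: Me₃Al, C[Al](C); I₂, II
Why: Negishi Zr-catalysed syn-methylalumination of the terminal alkyne puts the methyl on C8 and Al on C9, trans to the ring. Iodinolysis then gives the (E)-vinyl iodide with retention.

**Step 6**
Reactants: 11 (methyl (R)-lactate), 12 (TBSCl)
Product: 13, methyl (2R)-2-(TBSO)propanoate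
Conditions: TBSCl, imidazole, DMF, rt
Reagents that add atoms: TBSCl, CC(C)(C)[Si](C)(C)Cl
Why: Silylation of the secondary alcohol. The C18 stereocentre is untouched and becomes C18 (R).

**Step 7**
Reactants: 13
Product: 14, (2R)-2-(TBSO)propanal
Conditions: DIBAL-H (1.05 equiv), CH₂Cl₂, –78 °C
Reagents that add atoms: none
Why: Partial ester reduction stops at the aldehyde at low temperature; the crude aldehyde is used at once to limit epimerisation.

**Step 8**
Reactants: 14, 15 (cis-2-butene)
Product: 16, (3S,4R,5R)-5-(TBSO)-3-methylhex-1-en-4-ol (syn,syn)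
Conditions: (Z)-crotyl-B(Ipc)₂ [15, t-BuOK/n-BuLi; Ipc₂B-OMe from (–)-α-pinene; BF₃·OEt₂], THF, –78 °C; then NaOH/H₂O₂
Reagents that add atoms: cis-2-butene (15), C/C=C\C (crotyl unit)
Why: Brown crotylboration; the Z reagent gives the syn (C16/C17) relationship and the reagent's Re-face preference overrides the aldehyde's Felkin bias, setting C16 and C17 (the C17/C18 syn relationship is the mismatched sense).

**Step 9**
Reactants: 16, 17 (MeOTf)
Product: 18, tert-butyl{[(2R,3R,4S)-3-methoxy-4-methylhex-5-en-2-yl]oxy}dimethylsilane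
Conditions: MeOTf, 2,6-di-t-Bu-4-methylpyridine, CH₂Cl₂, 0 °C→rt
Reagents that add atoms: MeOTf, COS(=O)(=O)C(F)(F)F
Why: O-methylation under non-basic conditions avoids 1,2-silyl migration; the terminal alkene and the stereocentres are unaffected.

**Step 10**
Reactants: 19 ((2R)-3-bromo-2-methylpropan-1-ol), 20 (isopropenylmagnesium bromide)
Product: 21, (2S)-2,4-dimethylpent-4-en-1-ol
Conditions: 20 (2.5 equiv), Li₂CuCl₄ (cat.), THF, –20→0 °C
Reagents that add atoms: isopropenylMgBr, C=C(C)[Mg]Br
Why: Cu-catalysed SN2 coupling of the primary bromide with the alkenyl Grignard (the alkoxide forms first). The C12 stereocentre is not involved and is carried through from the Roche-type building block.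

**Step 11**
Reactants: 18, 21
Product: 22, (2S,4E,6S,7R,8R)-8-(TBSO)-7-methoxy-2,4,6-trimethylnon-4-en-1-ol
Conditions: 21 (4 equiv), Hoveyda–Grubbs II (10 mol %), CH₂Cl₂, 40 °C
Reagents that add atoms: none
Why: Cross-metathesis of the monosubstituted alkene with the 1,1-disubstituted alkene releases ethylene and gives the E-trisubstituted alkene (the Me lies cis to the branched C16 side), which is the geometry needed for the epoxide.

**Step 12**
Reactants: 22
Product: 23, (2S,4R,5R,6R,7R,8R)-8-(TBSO)-4,5-epoxy-7-methoxy-2,4,6-trimethylnonan-1-ol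
Conditions: Shi ketone (D-fructose derived, 0.3 equiv), Oxone, K₂CO₃, Bu₄NHSO₄, MeCN/DMM/aq Na₂B₄O₇–EDTA, 0 °C
Reagents that add atoms: Oxone, OOS(=O)(=O)[O-].[K+] (supplies the epoxide O)
Why: Shi asymmetric epoxidation of an E-trisubstituted alkene gives the (14R,15R) epoxide by catalyst control; the free alcohol, OMe and OTBS survive at pH 10.5.

**Step 13**
Reactants: 23
Product: 24, (2S,4R,5R,6R,7R,8R)-8-(TBSO)-4,5-epoxy-7-methoxy-2,4,6-trimethylnonanal
Conditions: Dess–Martin periodinane, NaHCO₃, CH₂Cl₂, 0 °C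
Reagents that add atoms: none
Why: Buffered DMP oxidises the primary alcohol without opening the epoxide or removing the silyl ether; the crude aldehyde is used at once.

**Step 14**
Reactants: 24, 25 (dimethyl (1-diazo-2-oxopropyl)phosphonate)
Product: 26, (3S,5R,6R,7R,8R,9R)-9-(TBSO)-5,6-epoxy-8-methoxy-3,5,7-trimethyldec-1-yne
Conditions: 25, K₂CO₃, MeOH, 0 °C→rt
Reagents that add atoms: Ohira–Bestmann reagent, COP(=O)(OC)C(=[N+]=[N-])C(C)=O (supplies the terminal alkyne carbon C10)
Why: Ohira–Bestmann one-carbon homologation under mild base; the epoxide and TBS ether are stable, and C12 is not involved (its α-epimerisation is kept low by 0 °C).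

**Step 15**
Reactants: 26, 10
Product: 27, methyl 2-[(2R,5S,6S)-6-[(1E,3E,5S,7R,8R,9R,10R,11R)-11-(TBSO)-7,8-epoxy-10-methoxy-1,5,7,9-tetramethyldodeca-1,3-dien-1-yl]-5-methyloxan-2-yl]acetate
Conditions: Cy₂BH, THF, 0 °C; then 10, Pd(dppf)Cl₂ (10 mol %), K₃PO₄ (aq), THF, rt
Reagents that add atoms: none
Why: Cy₂BH hydroborates the terminal alkyne selectively (syn, giving the E-alkenylborane) and leaves the epoxide alone; Suzuki–Miyaura coupling with the vinyl iodide proceeds with retention to give the E,E-diene. No stereocentre is changed.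

**Step 16**
Reactants: 27
Product: 28, methyl 2-[(2R,5S,6S)-6-[(1E,3E,5S,7R,8R,9R,10R,11R)-7,8-epoxy-11-hydroxy-10-methoxy-1,5,7,9-tetramethyldodeca-1,3-dien-1-yl]-5-methyloxan-2-yl]acetate
Conditions: TBAF, AcOH, THF, rt
Reagents that add atoms: none
Why: Buffered fluoride removes the TBS group without base-induced retro-oxa-Michael ring opening or acid-induced epoxide opening.

**Step 17**
Reactants: 28
Product: 29, herboxidiene
Conditions: LiOH, THF/H₂O, rt; acidify to pH 5 (aq. NaH₂PO₄)
Reagents that add atoms: water, O (hydroxide oxygen in the acid)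
Why: Saponification of the methyl ester; the mild work-up keeps the tertiary epoxide intact.

## Compound list
1 | 3-(trimethylsilyl)prop-2-ynal | C[Si](C)(C)C#CC=O | starting material
2 | (E)-but-2-ene | C/C=C/C | starting material
3 | (3S,4S)-4-methyl-1-(trimethylsilyl)hex-5-en-1-yn-3-ol | C[Si](C)(C)C#C[C@@H](O)[C@@H](C)C=C | intermediate
4 | methyl (2E)-3-bromoprop-2-enoate | COC(=O)/C=C/Br | starting material
5 | methyl (2E,6S,7S)-7-hydroxy-6-methyl-9-(TMS)non-2-en-8-ynoate | COC(=O)/C=C/CC[C@H](C)[C@H](O)C#C[Si](C)(C)C | intermediate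
6 | methyl 2-[(2R,5S,6S)-5-methyl-6-(TMS-ethynyl)oxan-2-yl]acetate | C[Si](C)(C)C#C[C@H]1O[C@@H](CC(=O)OC)CC[C@@H]1C | intermediate
7 | methyl 2-[(2R,5S,6S)-6-ethynyl-5-methyloxan-2-yl]acetate | C#C[C@H]1O[C@@H](CC(=O)OC)CC[C@@H]1C | intermediate
8 | trimethylaluminium | C[Al](C)C | starting material
9 | iodine | II | starting material
10 | methyl 2-[(2R,5S,6S)-6-[(1E)-1-iodoprop-1-en-2-yl]-5-methyloxan-2-yl]acetate | I/C=C(\C)[C@H]1O[C@@H](CC(=O)OC)CC[C@@H]1C | intermediate
11 | methyl (R)-lactate | C[C@@H](O)C(=O)OC | starting material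
12 | tert-butyldimethylsilyl chloride | CC(C)(C)[Si](C)(C)Cl | starting material
13 | methyl (2R)-2-(TBSO)propanoate | C[C@@H](O[Si](C)(C)C(C)(C)C)C(=O)OC | intermediate
14 | (2R)-2-(TBSO)propanal | C[C@@H](O[Si](C)(C)C(C)(C)C)C=O | intermediate
15 | (Z)-but-2-ene | C/C=C\C | starting material
16 | (3S,4R,5R)-5-(TBSO)-3-methylhex-1-en-4-ol | C[C@@H](O[Si](C)(C)C(C)(C)C)[C@H](O)[C@@H](C)C=C | intermediate
17 | methyl triflate | COS(=O)(=O)C(F)(F)F | starting material
18 | tert-butyl{[(2R,3R,4S)-3-methoxy-4-methylhex-5-en-2-yl]oxy}dimethylsilane | C[C@@H](O[Si](C)(C)C(C)(C)C)[C@H](OC)[C@@H](C)C=C | intermediate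
19 | (2R)-3-bromo-2-methylpropan-1-ol | OC[C@@H](C)CBr | starting material
20 | isopropenylmagnesium bromide | C=C(C)[Mg]Br | starting material
21 | (2S)-2,4-dimethylpent-4-en-1-ol | OC[C@@H](C)CC(C)=C | intermediate
22 | (2S,4E,6S,7R,8R)-8-(TBSO)-7-methoxy-2,4,6-trimethylnon-4-en-1-ol | OC[C@@H](C)C/C(C)=C/[C@H](C)[C@@H](OC)[C@@H](C)O[Si](C)(C)C(C)(C)C | intermediate
23 | (2S,4R,5R,6R,7R,8R)-8-(TBSO)-4,5-epoxy-7-methoxy-2,4,6-trimethylnonan-1-ol | C[C@@H](O[Si](C)(C)C(C)(C)C)[C@H](OC)[C@@H](C)[C@H]1O[C@]1(C)C[C@H](C)CO | intermediate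
24 | corresponding (2S)-aldehyde (epoxy aldehyde) | C[C@@H](O[Si](C)(C)C(C)(C)C)[C@H](OC)[C@@H](C)[C@H]1O[C@]1(C)C[C@H](C)C=O | intermediate
25 | dimethyl (1-diazo-2-oxopropyl)phosphonate | COP(=O)(OC)C(=[N+]=[N-])C(C)=O | starting material
26 | (3S,5R,6R,7R,8R,9R)-9-(TBSO)-5,6-epoxy-8-methoxy-3,5,7-trimethyldec-1-yne | C[C@@H](O[Si](C)(C)C(C)(C)C)[C@H](OC)[C@@H](C)[C@H]1O[C@]1(C)C[C@H](C)C#C | intermediate
27 | TBS-protected herboxidiene methyl ester | CO[C@H]([C@@H](C)[C@H]1O[C@]1(C)C[C@H](C)/C=C/C=C(\C)[C@H]1O[C@@H](CC(=O)OC)CC[C@@H]1C)[C@@H](C)O[Si](C)(C)C(C)(C)C | intermediate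
28 | herboxidiene methyl ester | CO[C@H]([C@@H](C)[C@H]1O[C@]1(C)C[C@H](C)/C=C/C=C(\C)[C@H]1O[C@@H](CC(=O)OC)CC[C@@H]1C)[C@@H](C)O | intermediate
29 | herboxidiene | CO[C@H]([C@@H](C)[C@H]1O[C@]1(C)C[C@H](C)/C=C/C=C(\C)[C@H]1O[C@@H](CC(=O)O)CC[C@@H]1C)[C@@H](C)O | target

## Totals
Total steps: 17. Longest linear sequence: 11 (methyl (R)-lactate → 13 → 14 → 16 → 18 → 22 → 23 → 24 → 26 → 27 → 28 → 29, i.e. steps 6, 7, 8, 9, 11, 12, 13, 14, 15, 16, 17).

## Three steps most likely to fail
1. **Step 11 (cross-metathesis to the E-trisubstituted alkene).** The α-branched, hindered vinyl partner and the type III alkene may give low conversion or poor E/Z ratio.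
   - Fallback: ozonolyse 18 to the C15 aldehyde, then make the alkene by HWE olefination with triethyl 2-phosphonopropionate (E-enoate). Reduce to the E-allylic alcohol and use Sharpless asymmetric epoxidation, which also removes the dependence on Shi; then rebuild the C13–C12 link by alkylation.
2. **Step 8 (Z-crotylboration of 14).** The 17,18-syn product needs the reagent to override the aldehyde's Felkin preference (mismatched pair), so dr may be modest.
   - Fallback: switch the protecting group to PMB and use a chelation-controlled Z-crotyl addition (Z-crotylstannane/MgBr₂·OEt₂), which inherently gives the 17,18-syn relationship, then remove PMB with DDQ at the end.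
3. **Step 14 (Ohira–Bestmann on α-branched aldehyde 24).** C12 may epimerise under K₂CO₃/MeOH.
   - Fallback: avoid the α-chiral aldehyde. Convert alcohol 23 to the PT-sulfone (Mitsunobu with PT-SH, then oxidation) and form C10=C11 by Julia–Kocienski olefination with the THP enal (THP–C(Me)=CH–CHO).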